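**Remark on the chemistry (assumption):** the target has no stereocentre and no configurationally stable axis (the aryl ester bonds rotate freely), so it is achiral. "Single enantiomer" is therefore met by the compound itself, and no stereocontrol is required.

Atom labels used throughout: ring A = C1 (CO2Me), C2 (OMe), C3 (CH3), C4 (ester oxygen O4), C5 (CH3), C6 (CH3). Ring B = C1' (bears the depside carbonyl C7'), C2' (OH), C3' (CH3), C4' (OH), C5' (CHO), C6' (CH3).

## Analysis of the target

The target is a depside: two hexasubstituted benzene rings joined by a single aryl ester (C7'–O4), with no further ring and no chain. There are no stereocentres, so the difficulty is entirely one of substitution pattern and functional-group compatibility. The ester bond is flanked by four ortho substituents (2'-OH and 6'-CH3 on the acyl side, 3-CH3 and 5-CH3 on the phenol side), which makes a direct acylation of the phenol by the arene carboxylic acid slow. The sensitive groups are the aryl ester (transacylation by alkoxide or hydroxide), the aryl aldehyde at C5' (reduced under hydrogenolysis, oxidised in air under base) and the two free phenols of ring B. Three phenolic oxygens of the same type must end up different: O2 methylated, O4 acylated, O2'/O4' free. The feature that invites the key step is the atom sequence C7'(=O)–C1'–C2'(OH)–C3'–C4'(OH)–C5'–C6'(CH3). Oxygen sits on alternate carbons, the pattern of a folded tetraketide in which C1'–C6' is an aldol bond and C7' is the acyl terminus. Ring B and the hindered ester bond can therefore be made together from an open chain whose C7' is a ketene carbon.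

## Retrosynthetic reasoning

**14 to 13.** The C5'–CHO bond is cut last. C5' is the only aromatic C–H in the whole of 13 (ring A is hexasubstituted), and it lies ortho to the 4'-OH and para to the 2'-OH. A Rieche formylation therefore has one possible site, and the aldehyde is never exposed to the hydrogenation and base steps of the route.

**13 to 4 + 9 (key disconnection).** Two bonds are cut together: the ester bond C7'–O4 and the ring bond C1'–C6'. This opens ring B to the triketo aryl ester 11, whose chain atoms C1–C8 map onto C7', C1', C2', C3', C4', C5', C6' and the 6'-methyl. Ester 11 is traced to acylketene 10 plus phenol 9, and 10 to the diketo-dioxinone 4 by cycloreversion. The cut is made here because the crowded ester bond is then formed at an sp carbon that has no ortho substituents yet, and because the oxygenation pattern of ring B falls out of the chain without any protecting group. The forward reaction has to achieve capture of 10 by the O–H of 9, an aldol closure of C2 onto C7 via 12, and dehydration to the arene.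

**4 to 3 to 2 to 1.** The chain of 4 is cut at the bond between its CH2 and the terminal acetyl carbon (dianion acylation of 3). Ketone 3 is cut at the bond between the CH(CH3) carbon and the ketone carbon (γ-acylation of the dienolate of 2). Dioxinone 2 is cut at its new C–CH3 bond (γ-methylation of 1). The future 3'-methyl is thus placed on the chain before the ring exists, so no regioselective C-methylation of an arene is needed.

**9 to 8 to 7 to 5.** The 5-methyl of 9 is traced to a formyl group and the free 4-OH to a benzyl ether, both released in one hydrogenation of 8. The formyl group of 8 goes in at the only free ring position of 7. The two ether groups of 7 come from 5, whose hydroxyls differ in reactivity: the 2-OH is hydrogen-bonded to the ester and the 4-OH is not. The mono-ether 6 is therefore formed first and methylated in the same flask.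

## Alternatives that were turned down

**Alternative 1:** (textbook) Disconnection of the ester bond C7'–O4 only. The forward key step would be acylation of 9 with the protected acid A1 (2,4-bis(benzyloxy)-5-formyl-3,6-dimethylbenzoic acid) under anhydride or carbodiimide activation to give the protected depside A2, followed by debenzylation. It was turned down for three reasons. The acyl carbon of A1 and the oxygen of 9 each carry two ortho substituents, so the coupling forms a tetra-ortho-substituted aryl benzoate. The deprotection is in conflict with the aldehyde: hydrogenolysis would reduce the aryl formyl group (the reactivity used on purpose in step 6), and a boron trihalide would threaten the C2 methyl ether next to the ester. Finally, A1 would need about five steps from 5, including hydrolysis of a doubly ortho-substituted ester to an acid that is prone to decarboxylation.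

**Alternative 2:** Disconnection of ring B at C1'–C2' and C5'–C6' ([4+2] benzannulation). The forward key step would be a Diels–Alder reaction of the aryl but-2-ynoate A3 (the but-2-ynoyl ester of 9) with the 1,3-bis(silyloxy)diene A4, followed by loss of methanol to give 13. The regiochemistry is correct in principle, since the nucleophilic CH2 terminus of A4 would bond to the methyl-bearing alkyne carbon. It was turned down because a β-methyl ynoate is a poor dienophile and would need temperatures at which the tetrasubstituted ketene acetal A4 decomposes or transfers silicon. The activated aryl ester of A3 also offers A4 a competing C-acylation site. The route still needs a separate esterification to make A3, so nothing is saved.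

**Alternative 3:** (biomimetic late-stage oxidation) Disconnection of the C5' formyl oxygen: both rings from the same trimethylated unit, and oxidation of the 5'-methyl of depside A5 to the aldehyde by a quinone-methide-type dehydrogenation para to the 2'-OH. It was turned down because A5 carries six C-methyl groups, three of them on ring B. The 3'-methyl is ortho to two hydroxyls and can also be oxidised; the 2'-OH is tied up in a hydrogen bond to the ester; and the ring is deactivated by the acyl group. Over-oxidation to the acid is also likely. In addition, A5 itself can only be made by the hindered esterification of Alternative 1, so the hardest bond is not addressed.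

Key step: step 7

## Route

**Step 1**
Reactants: 1 2,2,6-trimethyl-4H-1,3-dioxin-4-one
Product: 2 6-ethyl-2,2-dimethyl-4H-1,3-dioxin-4-one
Conditions: LDA, THF/DMPU, −78 °C; MeI, −78 → −40 °C
Reagents that add atoms: iodomethane, CI
Why: LDA removes a proton of the C6 methyl group to give the lithium dienolate, which should be alkylated at its γ-carbon by the small electrophile (γ-alkylation of a dioxinone dienolate, an acetoacetate γ-anion equivalent); low temperature and a slight deficit of MeI limit double alkylation.

**Step 2**
Reactants: 2 6-ethyl-2,2-dimethyl-4H-1,3-dioxin-4-one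
Product: 3 2,2-dimethyl-6-(3-oxobutan-2-yl)-4H-1,3-dioxin-4-one (racemic, enolisable)
Conditions: 2 (2.0 equiv), LiHMDS (2.0 equiv), THF, −78 °C; AcCl (1.0 equiv), −78 °C; dil. aq. HCl
Reagents that add atoms: acetyl chloride, CC(=O)Cl
Why: The lithium dienolate of 2 should be C-acylated at its γ-carbon (crossed Claisen-type γ-acylation of a dioxinone dienolate); the second equivalent of dienolate takes up the more acidic product proton, and the new CH(CH3) centre is racemic and is later absorbed into the arene.

**Step 3**
Reactants: 3 2,2-dimethyl-6-(3-oxobutan-2-yl)-4H-1,3-dioxin-4-one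
Product: 4 6-(3,5-dioxohexan-2-yl)-2,2-dimethyl-4H-1,3-dioxin-4-one (racemic, mixture of enol forms)
Conditions: LDA (2.2 equiv), THF, −78 °C; MeC(O)N(OMe)Me, −78 → −20 °C; dil. aq. HCl
Reagents that add atoms: N-methoxy-N-methylacetamide, CC(=O)N(C)OC
Why: Two equivalents of LDA should give the dianion (first at the doubly activated methine, then at the acetyl methyl), whose terminal, more basic carbanion adds to the N-methoxy-N-methylamide; the chelated tetrahedral adduct persists until the quench, so neither a second addition nor proton exchange with the product occurs (dianion Claisen acylation of a keto-dioxinone).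

**Step 4**
Reactants: 5 methyl 2,4-dihydroxy-3,6-dimethylbenzoate
Product: 7 methyl 4-(benzyloxy)-2-methoxy-3,6-dimethylbenzoate, via monobenzyl ether 6 (not isolated)
Conditions: BnBr (1.05 equiv), K2CO3, DMF, rt; then MeI (3 equiv), 50 °C
Reagents that add atoms: benzyl bromide, BrCc1ccccc1; iodomethane, CI
Why: Two Williamson etherifications in one flask: the 4-OH, which is not hydrogen-bonded and is the more acidic, should be benzylated at room temperature, whereas the 2-OH, chelated to the ester carbonyl, reacts only with the small electrophile on warming, so the two oxygens are differentiated without isolating 6.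

**Step 5**
Reactants: 7 methyl 4-(benzyloxy)-2-methoxy-3,6-dimethylbenzoate
Product: 8 methyl 4-(benzyloxy)-5-formyl-2-methoxy-3,6-dimethylbenzoate
Conditions: Cl2CHOMe, TiCl4, CH2Cl2, −78 → 0 °C; H2O
Reagents that add atoms: dichloromethyl methyl ether, COC(Cl)Cl; water, O
Why: Rieche formylation; C5 is the only ring C–H of 7 and is activated ortho to the benzyloxy and para to the methoxy group, so there is no regiochemical choice, and any Lewis-acid debenzylation is harmless because the benzyl group is removed in step 6 anyway.

**Step 6**
Reactants: 8 methyl 4-(benzyloxy)-5-formyl-2-methoxy-3,6-dimethylbenzoate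
Product: 9 methyl 4-hydroxy-2-methoxy-3,5,6-trimethylbenzoate
Conditions: H2 (3 bar), 10% Pd/C, AcOH, cat. conc. HCl, rt
Reagents that add atoms: none
Why: Pd-catalysed hydrogenolysis should cleave the O-benzyl bond and, under acid catalysis, take the electron-rich aryl formyl group down to methyl (C=O hydrogenation followed by benzylic C–O hydrogenolysis); the methyl ester, the aryl methyl ether and the ring are inert under these conditions.

**Step 7**
Reactants: 4 6-(3,5-dioxohexan-2-yl)-2,2-dimethyl-4H-1,3-dioxin-4-one; 9 methyl 4-hydroxy-2-methoxy-3,5,6-trimethylbenzoate
Product: 13 methyl 4-[(2,4-dihydroxy-3,6-dimethylbenzoyl)oxy]-2-methoxy-3,5,6-trimethylbenzoate, via acylketene 10 (not isolated), via triketo ester 11 (not isolated), via aldol adduct 12 (not isolated)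
Conditions: slow addition of 4 to 9 (2 equiv), PhMe, 110 °C; then Et3N, rt; then TFA, rt
Reagents that add atoms: none
Why: Heating 4 should trigger retro-[4+2] loss of acetone to acylketene 10, whose sp-hybridised C1 is attacked by the O–H of 9 in a pseudopericyclic addition that is little affected by the two ortho methyl groups of 9, giving triketo ester 11 with the depside C–O bond already in place. Et3N then enolises C2 (between ester and ketone), which adds to the C7 methyl ketone, and TFA dehydrates aldol adduct 12, which tautomerises to the aromatic ring B of 13. The closest known reaction type is the thermolysis of diketo-dioxinones with alcohols followed by aldol aromatisation to resorcylates, together with the capture of acylketenes by phenols. The only ring closed is ring B, by C2–C7 bond formation (C1'–C6' in 13) in a 6-(enolendo)-exo-trig aldol. No stereocentre is created in 13; the labile CH(CH3) centre of 4, 10 and 11 and the two sp3 centres of 12 are uncontrolled and are erased on aromatisation. Intermolecular O–H capture has to win over closure of the C5 enol oxygen onto the ketene, and this is secured by slow addition of 4 into an excess of hot 9. Ring closure has to go C2 onto C7 rather than C8 onto C3 or C6 onto the aryl ester (Claisen); this is secured by the weak amine base, by the C4 methyl group that shields the C3 carbonyl, and by C7 being the least hindered ketone, while reversible loss of aryloxide from 11 only regenerates 10 in the presence of 9.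

**Step 8**
Reactants: 13 methyl 4-[(2,4-dihydroxy-3,6-dimethylbenzoyl)oxy]-2-methoxy-3,5,6-trimethylbenzoate
Product: 14 methyl 4-[(5-formyl-2,4-dihydroxy-3,6-dimethylbenzoyl)oxy]-2-methoxy-3,5,6-trimethylbenzoate (target)
Conditions: Cl2CHOMe, TiCl4, CH2Cl2, −40 → 0 °C; dil. aq. HCl
Reagents that add atoms: dichloromethyl methyl ether, COC(Cl)Cl; water, O
Why: Rieche formylation; C5' is the only aromatic C–H in 13, ortho to the 4'-OH and para to the 2'-OH, and the titanium phenoxide should deliver the electrophile to that ortho position, while the acidic, non-nucleophilic conditions leave the depside ester, the methyl ester and the aryl methyl ether in place.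

## Compound list

1 | 2,2,6-trimethyl-4H-1,3-dioxin-4-one | CC1=CC(=O)OC(C)(C)O1 | starting material
2 | 6-ethyl-2,2-dimethyl-4H-1,3-dioxin-4-one | CCC1=CC(=O)OC(C)(C)O1 | intermediate
3 | 2,2-dimethyl-6-(3-oxobutan-2-yl)-4H-1,3-dioxin-4-one (racemic) | CC(=O)C(C)C1=CC(=O)OC(C)(C)O1 | intermediate
4 | 6-(3,5-dioxohexan-2-yl)-2,2-dimethyl-4H-1,3-dioxin-4-one (racemic) | CC(=O)CC(=O)C(C)C1=CC(=O)OC(C)(C)O1 | intermediate
5 | methyl 2,4-dihydroxy-3,6-dimethylbenzoate | COC(=O)c1c(C)cc(O)c(C)c1O | starting material
6 | methyl 4-(benzyloxy)-2-hydroxy-3,6-dimethylbenzoate | COC(=O)c1c(C)cc(OCc2ccccc2)c(C)c1O | intermediate (not isolated)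
7 | methyl 4-(benzyloxy)-2-methoxy-3,6-dimethylbenzoate | COC(=O)c1c(C)cc(OCc2ccccc2)c(C)c1OC | intermediate
8 | methyl 4-(benzyloxy)-5-formyl-2-methoxy-3,6-dimethylbenzoate | COC(=O)c1c(C)c(C=O)c(OCc2ccccc2)c(C)c1OC | intermediate
9 | methyl 4-hydroxy-2-methoxy-3,5,6-trimethylbenzoate | COC(=O)c1c(C)c(C)c(O)c(C)c1OC | intermediate
10 | 4-methyl-3,5,7-trioxooct-1-en-1-one (acylketene, racemic) | CC(=O)CC(=O)C(C)C(=O)C=C=O | intermediate (not isolated)
11 | methyl 2-methoxy-3,5,6-trimethyl-4-[(4-methyl-3,5,7-trioxooctanoyl)oxy]benzoate (racemic) | COC(=O)c1c(C)c(C)c(OC(=O)CC(=O)C(C)C(=O)CC(C)=O)c(C)c1OC | intermediate (not isolated)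
12 | methyl 4-[(2,6-dihydroxy-3,6-dimethyl-4-oxocyclohex-1-ene-1-carbonyl)oxy]-2-methoxy-3,5,6-trimethylbenzoate (mixture of diastereomers) | COC(=O)c1c(C)c(C)c(OC(=O)C2=C(O)C(C)C(=O)CC2(C)O)c(C)c1OC | intermediate (not isolated)
13 | methyl 4-[(2,4-dihydroxy-3,6-dimethylbenzoyl)oxy]-2-methoxy-3,5,6-trimethylbenzoate | COC(=O)c1c(C)c(C)c(OC(=O)c2c(C)cc(O)c(C)c2O)c(C)c1OC | intermediate
14 | methyl 4-[(5-formyl-2,4-dihydroxy-3,6-dimethylbenzoyl)oxy]-2-methoxy-3,5,6-trimethylbenzoate | COC(=O)c1c(C)c(C)c(OC(=O)c2c(C)c(C=O)c(O)c(C)c2O)c(C)c1OC | target

## Step count and risk

Total step count: 8. Longest linear sequence: 5 steps (1 → 2 → 3 → 4 → 13 → 14, or 5 → 7 → 8 → 9 → 13 → 14).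

**Step 7 (key step).** The most likely failure is that capture of the acylketene by the hindered, electron-poor phenol O–H is slower than intramolecular closure of the C5 enol oxygen onto the ketene (pyranone formation). After capture, the activated aryloxy group may also be expelled by lactonisation or Claisen closure before the aldol step. The fallback builds the arene first and makes the ester bond afterwards. It sets out from 4: Et3N in CH2Cl2 at room temperature should cycloaromatise 4 with the dioxinone ring intact (its C5 carbon adds to the terminal ketone) to the benzodioxinone 7-hydroxy-2,2,5,8-tetramethyl-4H-1,3-benzodioxin-4-one F1. Irradiation of F1 at about 300 nm in CH2Cl2 in the presence of 9 should expel acetone and give the o-quinone ketene 3-hydroxy-2,5-dimethyl-6-(oxomethylidene)cyclohexa-2,4-dien-1-one F2, which 9 captures at its sp carbon. The fallback comes back to the route at 13.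

**Step 8.** The most likely failures are Lewis-acid cleavage of the C2 methyl ether (chelation of titanium between that oxygen and the neighbouring ester) and stalling of the substitution because the titanium bis-phenoxide of ring B aggregates. The fallback replaces the electrophilic formylation with a boron-templated hydroxymethylation followed by oxidation. It sets out from 13: phenylboronic acid, paraformaldehyde and catalytic propionic acid in refluxing toluene (water removal) should give, ortho to the 4'-OH only, the cyclic phenylboronate methyl 4-[(7-hydroxy-5,8-dimethyl-2-phenyl-4H-1,3,2-benzodioxaborinin-6-yl)carbonyloxy]-2-methoxy-3,5,6-trimethylbenzoate F3. Exchange with propane-1,3-diol should release the benzylic alcohol methyl 4-{[2,4-dihydroxy-5-(hydroxymethyl)-3,6-dimethylbenzoyl]oxy}-2-methoxy-3,5,6-trimethylbenzoate F4, and activated MnO2 in CH2Cl2 should oxidise it to the aldehyde. The fallback comes back to the route at 14.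

**Step 2.** The most likely failures are acylation of the γ-substituted dienolate at oxygen or at C5 instead of the hindered γ-carbon, and consumption of the acid chloride by deprotonation. The fallback reverses the order of the two C–C bond formations. It sets out from 1: γ-acetylation of the unsubstituted dienolate (LiHMDS, AcCl, THF, −78 °C) should give 2,2-dimethyl-6-(2-oxopropyl)-4H-1,3-dioxin-4-one F5. Its doubly activated methylene is then methylated as a soft carbanion (MeI, 1.0 equiv, K2CO3, acetone, rt). The fallback comes back to the route at 3 and makes step 1 unnecessary.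

**Step 3.** The most likely failures are incomplete formation of the dianion at the methyl-bearing methine, attack of the dianion on the dioxinone carbonyl of a second molecule, and O-acylation. The fallback avoids the dianion by bringing in the last four carbons as one masked unit. It sets out from 2: the lithium dienolate of 2 (LiHMDS, THF, −78 °C) is acylated with N-methoxy-N-methyl-2-(2-methyl-1,3-dioxolan-2-yl)acetamide F6, which is made from commercial ethyl (2-methyl-1,3-dioxolan-2-yl)acetate with MeNHOMe·HCl and i-PrMgCl. This should give the ketal 2,2-dimethyl-6-[4-(2-methyl-1,3-dioxolan-2-yl)-3-oxobutan-2-yl]-4H-1,3-dioxin-4-one F7, and aqueous oxalic acid in THF should remove the dioxolane. The fallback comes back to the route at 4.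

## Further compounds

F1 | step 7 | 7-hydroxy-2,2,5,8-tetramethyl-4H-1,3-benzodioxin-4-one | Cc1cc(O)c(C)c2OC(C)(C)OC(=O)c12
F2 | step 7 | 3-hydroxy-2,5-dimethyl-6-(oxomethylidene)cyclohexa-2,4-dien-1-one | O=C=C1C(C)=CC(O)=C(C)C1=O
F3 | step 8 | methyl 4-[(7-hydroxy-5,8-dimethyl-2-phenyl-4H-1,3,2-benzodioxaborinin-6-yl)carbonyloxy]-2-methoxy-3,5,6-trimethylbenzoate | COC(=O)c1c(C)c(C)c(OC(=O)c2c(C)c3COB(c4ccccc4)Oc3c(C)c2O)c(C)c1OC
F4 | step 8 | methyl 4-{[2,4-dihydroxy-5-(hydroxymethyl)-3,6-dimethylbenzoyl]oxy}-2-methoxy-3,5,6-trimethylbenzoate | COC(=O)c1c(C)c(C)c(OC(=O)c2c(C)c(CO)c(O)c(C)c2O)c(C)c1OC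
F5 | step 2 | 2,2-dimethyl-6-(2-oxopropyl)-4H-1,3-dioxin-4-one | CC(=O)CC1=CC(=O)OC(C)(C)O1
F6 | step 3 | N-methoxy-N-methyl-2-(2-methyl-1,3-dioxolan-2-yl)acetamide | CON(C)C(=O)CC1(C)OCCO1
F7 | step 3 | 2,2-dimethyl-6-[4-(2-methyl-1,3-dioxolan-2-yl)-3-oxobutan-2-yl]-4H-1,3-dioxin-4-one (racemic) | CC(C(=O)CC1(C)OCCO1)C1=CC(=O)OC(C)(C)O1
A1 | alternative 1 | 2,4-bis(benzyloxy)-5-formyl-3,6-dimethylbenzoic acid | O=Cc1c(C)c(C(=O)O)c(OCc2ccccc2)c(C)c1OCc1ccccc1
A2 | alternative 1 | methyl 4-{[2,4-bis(benzyloxy)-5-formyl-3,6-dimethylbenzoyl]oxy}-2-methoxy-3,5,6-trimethylbenzoate | COC(=O)c1c(C)c(C)c(OC(=O)c2c(C)c(C=O)c(OCc3ccccc3)c(C)c2OCc2ccccc2)c(C)c1OC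
A3 | alternative 2 | methyl 4-(but-2-ynoyloxy)-2-methoxy-3,5,6-trimethylbenzoate | CC#CC(=O)Oc1c(C)c(C)c(C(=O)OC)c(OC)c1C
A4 | alternative 2 | 1-methoxy-2-methyl-1,3-bis(trimethylsilyloxy)buta-1,3-diene | COC(O[Si](C)(C)C)=C(C)C(=C)O[Si](C)(C)C
A5 | alternative 3 | methyl 4-[(2,4-dihydroxy-3,5,6-trimethylbenzoyl)oxy]-2-methoxy-3,5,6-trimethylbenzoate | COC(=O)c1c(C)c(C)c(OC(=O)c2c(C)c(C)c(O)c(C)c2O)c(C)c1OC
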